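**Retrosynthetic overview**

1. Numbering: left decalin C1–C10 (C3–OH, C4 gem-dimethyl, C7=C8, C8–Me), linker C11–C12, right decalin C1′–C10′ (C8′–Me). The strategy rests on ring B of each half (C5–C10): the C5 stereocentre beside the C4 gem-dimethyl carbon, the quaternary C10 and the methyl-bearing C8 beside C9 are the skeleton of (R)-carvone (C=O = C9, MeC=CH = C8=C7, stereocentre = C5, isopropenyl = C4 plus one methyl).
2. Target ⇐ C12 ketone (Wolff–Kishner) ⇐ Carroll rearrangement of a 7β-yl β-keto ester, which forms C9–C11 and moves the alkene to C7=C8 ⇐ left 7β-ol (C8=C9) + right C12 acid.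
3. Both partners ⇐ one silylated decalin enone (3β-OTBS, C7=C8, C9=O): the left one by epoxidation, Wharton transposition, oxidation and Luche reduction; the right one by hydrogenation/epimerisation, methylenation, hydroboration and oxidation.
4. Decalin enone ⇐ closure of ring A through the C3–C4 bond: hydrogen-atom transfer to the isopropenyl group and 6-exo addition of the C4 radical to a C3 aldehyde; the aldehyde ⇐ (R)-carvone by α′-methylation, α′-allylation and hydroboration/oxidation.
5. Ring order: ring B is bought as carvone, ring A is closed in step 5, and the same bicycle serves as rings A/B and A′/B′.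

Key step: step 5

Remark: the target SMILES is read as 3β,3′β-diol, 5α,5′α-H, 9α,9′α-H, 10β,10′β-methyl and 8′α-methyl (8′β-H); α/β are used in this sterol-like sense throughout.

**Step 1**
Reactants: 1 (R)-carvone; 2 iodomethane
Product: 4 trans-6-methylcarvone, via lithium dienolate 3 (not isolated)
Conditions: LiN(iPr)2 (LDA), THF, −78 °C; MeI, −78 → 0 °C
Reagents that add atoms: iodomethane, CI
Why: Kinetic α′-deprotonation gives the cross-conjugated dienolate, whose C-methylation (enolate alkylation) installs the future C10 methyl mainly anti to the isopropenyl group; the configuration at this carbon is of no consequence because it is planarised again in step 2.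

**Step 2**
Reactants: 4 trans-6-methylcarvone; 5 allyl bromide
Product: 7 6-allyl-6-methylcarvone (methyl cis, allyl trans to isopropenyl), via lithium enolate 6 (not isolated)
Conditions: LiN(iPr)2 (LDA), THF, −78 → 0 °C; DMPU, allyl bromide, −78 °C → rt
Reagents that add atoms: allyl bromide, C=CCBr
Why: Enolate alkylation of the tetrasubstituted enolate takes place on the face opposite to the neighbouring isopropenyl group, so the allyl group enters trans and the methyl ends cis to it, which sets the quaternary future C10 with its β-methyl.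

**Step 3**
Reactants: 7 6-allyl-6-methylcarvone
Product: 9 6-(3-hydroxypropyl)-6-methylcarvone, via alkyldisiamylborane 8 (not isolated)
Conditions: Sia2BH (from BH3·SMe2 and 2-methylbut-2-ene, THF, 0 °C), THF, 0 °C; then NaBO3·4H2O, H2O, rt
Reagents that add atoms: sodium perborate, [Na+].[Na+].O[B-]1(O)OO[B-](O)(O)OO1
Why: Hydroboration–oxidation; the bulky dialkylborane adds anti-Markovnikov to the monosubstituted allyl alkene much faster than to the hindered 1,1-disubstituted isopropenyl alkene or the neopentyl-type conjugated ketone, and perborate oxidises the C–B bond without the strongly basic peroxide that would epoxidise the enone.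

**Step 4**
Reactants: 9 6-(3-hydroxypropyl)-6-methylcarvone
Product: 10 6-methyl-6-(3-oxopropyl)carvone (key precursor)
Conditions: Dess–Martin periodinane, CH2Cl2, rt
Reagents that add atoms: none
Why: Dess–Martin oxidation converts the primary alcohol into the aldehyde under neutral conditions that leave the enone and the isopropenyl group untouched and cannot over-oxidise.

**Step 5**
Reactants: 10 6-methyl-6-(3-oxopropyl)carvone
Product: 11 3β-hydroxy-4,4,8,10-tetramethyl trans-decal-7-en-9-one (5α-H, 10β-Me)
Conditions: Fe(acac)3 (0.3 equiv), PhSiH3 (2.5 equiv), degassed EtOH, 60 °C, 0.02 M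
Reagents that add atoms: none
Why: An iron hydride generated from trivalent iron Fe(acac)3 and PhSiH3 in EtOH transfers a hydrogen atom to the CH2 terminus of the isopropenyl group, which creates the second C4 methyl and the tertiary C4 radical; this radical adds to the C3 aldehyde carbon, and the C3 alkoxy radical is reduced by divalent iron and protonated by EtOH, which returns trivalent iron. The closest known reaction type is the iron-hydride HAT-initiated reductive radical cyclization of alkene-tethered carbonyl compounds, together with the HAT-initiated radical addition of unactivated alkenes to aldehydes. Ring A (C3, C4, C5, C10, C1, C2) closes in the 6-exo-trig mode through the C3–C4 bond, and its trans fusion to ring B is fixed beforehand because the C5 and C10 arms are trans and both equatorial on the carvone ring. The new C3 stereocentre is controlled by a chair transition state in which the carbonyl oxygen lies pseudoequatorial, away from the axial hydrogens at C1 and C5, so the 3β (equatorial) alcohol should form, helped by the reversibility of the addition. The step needs hydrogen-atom transfer to the isopropenyl group and not to the enone, which the substrate secures because the electron-rich 1,1-disubstituted alkene is a far better hydrogen-atom acceptor than the electron-poor C7=C8 bond and because the C4 radical could reach C7 or C9 only through a four-membered ring; high dilution keeps addition to the enone of a second molecule low.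

**Step 6**
Reactants: 11 3β-hydroxy decalin enone
Product: 12 3β-(tert-butyldimethylsilyloxy)-4,4,8,10-tetramethyl trans-decal-7-en-9-one
Conditions: TBSCl, imidazole, DMAP (cat.), DMF, 40 °C
Reagents that add atoms: tert-butyldimethylsilyl chloride, CC(C)(C)[Si](C)(C)Cl
Why: Silyl ether formation at the only hydroxyl group masks C3–OH for the oxidations, the organometallic steps and the acylations that follow.

**Step 7**
Reactants: 12 silyl ether enone
Product: 13 7α,8α-epoxy-3β-silyloxy-9-ketone
Conditions: 30% H2O2, NaOH (aq), MeOH/THF, 0 °C → rt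
Reagents that add atoms: hydrogen peroxide, OO
Why: Weitz–Scheffer nucleophilic epoxidation; hydroperoxide adds to C7 of the enone and the enolate closes onto oxygen, expected from the α face away from the axial C10 methyl, and the facial outcome is of no consequence because C8 and C7 become sp2 again in steps 8 and 9.

**Step 8**
Reactants: 13 epoxy ketone
Product: 15 7α-hydroxy-3β-silyloxy-8-methyl decal-8(9)-ene, via epoxy hydrazone 14 (not isolated)
Conditions: N2H4·H2O, AcOH (cat.), MeOH, 0 °C → rt
Reagents that add atoms: none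
Why: Wharton transposition; the hydrazone opens the epoxide to a vinyl diazene that loses N2, which moves the oxygen from C9 to C7 and the alkene to C8=C9 with retention at C7.

**Step 9**
Reactants: 15 7α-allylic alcohol
Product: 16 3β-silyloxy-8-methyl decal-8(9)-en-7-one
Conditions: Dess–Martin periodinane, CH2Cl2, 0 °C → rt
Reagents that add atoms: none
Why: Dess–Martin oxidation of the allylic alcohol gives the transposed enone and so erases the C7 configuration that the epoxidation had set.

**Step 10**
Reactants: 16 transposed enone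
Product: 17 7β-hydroxy-3β-silyloxy-8-methyl decal-8(9)-ene
Conditions: NaBH4, CeCl3·7H2O, MeOH, −40 °C
Reagents that add atoms: none
Why: Luche reduction; axial hydride delivery to C7 from the α face should give the pseudoequatorial 7β-alcohol, as in the reduction of carvone to cis-carveol, and this is the C7 configuration that the later suprafacial shift needs.

**Step 11**
Reactants: 12 silyl ether enone
Product: 19 3β-silyloxy-8α-methyl trans-decalin-9-one, via 8β-methyl ketone 18 (not isolated)
Conditions: H2 (1 atm), 10% Pd/C, EtOAc, rt; filter; NaOMe, MeOH, rt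
Reagents that add atoms: none
Why: Catalytic hydrogenation saturates C7=C8, and base-mediated epimerisation α to the C9 ketone then places the C8 methyl equatorial (8α), since an 8β-methyl would be 1,3-diaxial to the C10 methyl; the C8′ stereocentre of the target is thus set under thermodynamic control.

**Step 12**
Reactants: 19 8α-methyl decalin-9-one; 20 methyltriphenylphosphonium bromide
Product: 21 9′-methylene-3′β-silyloxy-8′α-methyl decalin (right-half numbering, exocyclic C9′=C12)
Conditions: KOtBu, toluene, 100 °C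
Reagents that add atoms: methyltriphenylphosphonium bromide, C[P+](c1ccccc1)(c1ccccc1)c1ccccc1.[Br-]
Why: Wittig methylenation with the smallest ylide at elevated temperature is a known answer to hindered 2,2,6-trisubstituted cyclohexanones, and the basic medium can only keep C8′ at its more stable 8′α-methyl configuration.

**Step 13**
Reactants: 21 exocyclic alkene
Product: 23 C12 primary alcohol (9′β-CH2OH, 9′α-H, 8′α-Me), via B-alkyl-9-BBN adduct 22 (not isolated)
Conditions: 9-BBN, THF, 65 °C; then NaOH (aq), 30% H2O2, 0 °C → rt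
Reagents that add atoms: hydrogen peroxide, OO
Why: Hydroboration–oxidation; boron adds to the terminal C12 and hydrogen to C9′ from the α face, opposite to the axial C10′ methyl that shields the β face, which sets 9′α-H with the equatorial CH2OH arm.

**Step 14**
Reactants: 23 C12 alcohol
Product: 25 C12 carboxylic acid (9′β-CO2H), via C12 aldehyde 24 (not isolated)
Conditions: TEMPO (cat.), NaClO2, NaOCl (cat.), MeCN/phosphate buffer pH 6.7, 35 °C
Reagents that add atoms: sodium chlorite, [Na+].[O-]Cl=O
Why: TEMPO/hypochlorite oxidation to the aldehyde with in-situ chlorite oxidation to the acid is a mild buffered one-flask oxidation of primary alcohols that spares the silyl ether, and C9′ keeps its more stable equatorial configuration.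

**Step 15**
Reactants: 25 C12 acid; 26 Meldrum's acid
Product: 28 C12 acyl Meldrum's acid (enol form), via C12 acid chloride 27 (not isolated)
Conditions: (COCl)2, DMF (cat.), CH2Cl2, 0 °C → rt; concentrate; Meldrum's acid, pyridine, DMAP (cat.), CH2Cl2, 0 °C → rt
Reagents that add atoms: Meldrum's acid, CC1(C)OC(=O)CC(=O)O1
Why: C-acylation of Meldrum's acid by the acid chloride gives the acyl Meldrum's acid, a storable acylketene precursor in which C11 and the future ester carbonyl are already attached to C12.

**Step 16**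
Reactants: 17 7β-allylic alcohol; 28 acyl Meldrum's acid
Product: 30 7β-yl β-keto ester (C7–O–CO–C11H2–C12(=O)–C9′), via acylketene 29 (not isolated)
Conditions: toluene, 100 °C
Reagents that add atoms: none
Why: Thermolysis of the acyl Meldrum's acid (retro-[4+2] loss of acetone and CO2) gives an acylketene, which the secondary allylic alcohol traps at the unhindered ketene carbon to give the β-keto ester without touching the C7 configuration.

**Step 17**
Reactants: 30 β-keto ester
Product: 32 bis-silyl C12 ketone (C7=C8, 9α-H, C9–C11H2–C12(=O)–C9′), via β-keto acid 31 (not isolated)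
Conditions: degassed 1,2-dichlorobenzene, 180 °C, sealed tube
Reagents that add atoms: none
Why: Carroll rearrangement; the enol of the allylic β-keto ester undergoes a suprafacial [3,3]-sigmatropic shift through a boat-like ring B conformer that breaks C7–O and forms C9–C11 on the β face from which the oxygen leaves, setting 9α-H and moving the alkene to C7=C8, and the β-keto acid loses CO2 at this temperature.

**Step 18**
Reactants: 32 bis-silyl C12 ketone
Product: 33 3β,3′β-dihydroxy C12 ketone
Conditions: HF·pyridine, pyridine/THF, 0 °C → rt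
Reagents that add atoms: none
Why: Fluoride-mediated desilylation with buffered HF·pyridine cleaves both silyl ethers while leaving the trisubstituted C7=C8 alkene in place, and frees the diol before the strongly basic last step so that no protecting group has to survive it.

**Step 19**
Reactants: 33 keto diol
Product: 35 CNP0194061.1 (target), via C12 hydrazone 34 (not isolated)
Conditions: N2H4·H2O, KOH, diethylene glycol, 130 °C, then 200 °C with removal of water
Reagents that add atoms: none
Why: Wolff–Kishner reduction (Huang-Minlon procedure) converts the C12 carbonyl into CH2 through the hydrazone with loss of N2; hydroxyl groups and the isolated γ,δ-alkene are inert to it, C9 is not enolisable, and base equilibration α to the ketone can only favour the equatorial 9′α-H configuration already present.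

**Compound list**

1 | (R)-carvone, (5R)-2-methyl-5-(prop-1-en-2-yl)cyclohex-2-en-1-one | CC1=CC[C@H](CC1=O)C(C)=C | starting material
2 | iodomethane | CI | starting material
3 | lithium dienolate of 1 (O–C1=C6, carvone numbering) | CC1=CC[C@@H](C(C)=C)C=C1[O-].[Li+] | intermediate
4 | trans-6-methylcarvone, (5R,6S)-2,6-dimethyl-5-(prop-1-en-2-yl)cyclohex-2-en-1-one (major epimer; the C6 epimer mixture is used) | CC1=CC[C@@H](C(C)=C)[C@H](C)C1=O | intermediate
5 | allyl bromide | C=CCBr | starting material
6 | lithium enolate of 4 (tetrasubstituted O–C1=C6) | CC1=CC[C@@H](C(C)=C)C(C)=C1[O-].[Li+] | intermediate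
7 | (5S,6S)-6-allyl-2,6-dimethyl-5-(prop-1-en-2-yl)cyclohex-2-en-1-one (methyl cis, allyl trans to isopropenyl) | CC1=CC[C@@H](C(C)=C)[C@](C)(CC=C)C1=O | intermediate
8 | bis(3-methylbutan-2-yl)[3-(ring C6)propyl]borane adduct of 7 | CC1=CC[C@@H](C(C)=C)[C@](C)(CCCB(C(C)C(C)C)C(C)C(C)C)C1=O | intermediate
9 | (5S,6S)-6-(3-hydroxypropyl)-2,6-dimethyl-5-(prop-1-en-2-yl)cyclohex-2-en-1-one | CC1=CC[C@@H](C(C)=C)[C@](C)(CCCO)C1=O | intermediate
10 | (5S,6S)-2,6-dimethyl-6-(3-oxopropyl)-5-(prop-1-en-2-yl)cyclohex-2-en-1-one | CC1=CC[C@@H](C(C)=C)[C@](C)(CCC=O)C1=O | intermediate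
11 | 3β-hydroxy-4,4,8,10β-tetramethyl-5α-decal-7-en-9-one | CC1=CC[C@H]2C(C)(C)[C@@H](O)CC[C@]2(C)C1=O | intermediate
12 | 3β-TBS ether of 11 | CC1=CC[C@H]2C(C)(C)[C@@H](O[Si](C)(C)C(C)(C)C)CC[C@]2(C)C1=O | intermediate
13 | 7α,8α-epoxy-3β-TBSO-4,4,8,10-tetramethyl-5α-decalin-9-one | C[C@@]12O[C@@H]1C[C@H]3C(C)(C)[C@@H](O[Si](C)(C)C(C)(C)C)CC[C@]3(C)C2=O | intermediate
14 | C9 hydrazone of 13 | C[C@@]12O[C@@H]1C[C@H]3C(C)(C)[C@@H](O[Si](C)(C)C(C)(C)C)CC[C@]3(C)C2=NN | intermediate
15 | 7α-hydroxy-3β-TBSO-4,4,8,10-tetramethyl-5α-decal-8(9)-ene | O[C@@H]1C[C@H]2C(C)(C)[C@@H](O[Si](C)(C)C(C)(C)C)CC[C@]2(C)C=C1C | intermediate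
16 | 3β-TBSO-4,4,8,10-tetramethyl-5α-decal-8(9)-en-7-one | O=C1C[C@H]2C(C)(C)[C@@H](O[Si](C)(C)C(C)(C)C)CC[C@]2(C)C=C1C | intermediate
17 | 7β-hydroxy-3β-TBSO-4,4,8,10-tetramethyl-5α-decal-8(9)-ene | O[C@H]1C[C@H]2C(C)(C)[C@@H](O[Si](C)(C)C(C)(C)C)CC[C@]2(C)C=C1C | intermediate
18 | 3β-TBSO-4,4,8β,10-tetramethyl-5α-decalin-9-one (kinetic C8 epimer) | C[C@H]1CC[C@H]2C(C)(C)[C@@H](O[Si](C)(C)C(C)(C)C)CC[C@]2(C)C1=O | intermediate
19 | 3β-TBSO-4,4,8α,10-tetramethyl-5α-decalin-9-one | C[C@@H]1CC[C@H]2C(C)(C)[C@@H](O[Si](C)(C)C(C)(C)C)CC[C@]2(C)C1=O | intermediate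
20 | methyltriphenylphosphonium bromide | C[P+](c1ccccc1)(c1ccccc1)c1ccccc1.[Br-] | starting material
21 | 9′-methylene-3′β-TBSO-4′,4′,8′α,10′-tetramethyl-5′α-decalin | C[C@@H]1CC[C@H]2C(C)(C)[C@@H](O[Si](C)(C)C(C)(C)C)CC[C@]2(C)C1=C | intermediate
22 | 9-(C12-yl)-9-borabicyclo[3.3.1]nonane adduct of 21 (9′α-H) | C[C@@H]1CC[C@H]2C(C)(C)[C@@H](O[Si](C)(C)C(C)(C)C)CC[C@]2(C)[C@H]1CB1C2CCCC1CCC2 | intermediate
23 | 9′β-(hydroxymethyl)-3′β-TBSO-4′,4′,8′α,10′-tetramethyl-5′α-decalin | C[C@@H]1CC[C@H]2C(C)(C)[C@@H](O[Si](C)(C)C(C)(C)C)CC[C@]2(C)[C@H]1CO | intermediate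
24 | corresponding 9′β-carbaldehyde (C12 aldehyde) | C[C@@H]1CC[C@H]2C(C)(C)[C@@H](O[Si](C)(C)C(C)(C)C)CC[C@]2(C)[C@H]1C=O | intermediate
25 | corresponding 9′β-carboxylic acid (C12 acid) | C[C@@H]1CC[C@H]2C(C)(C)[C@@H](O[Si](C)(C)C(C)(C)C)CC[C@]2(C)[C@H]1C(=O)O | intermediate
26 | Meldrum's acid, 2,2-dimethyl-1,3-dioxane-4,6-dione | CC1(C)OC(=O)CC(=O)O1 | starting material
27 | C12 acid chloride | C[C@@H]1CC[C@H]2C(C)(C)[C@@H](O[Si](C)(C)C(C)(C)C)CC[C@]2(C)[C@H]1C(=O)Cl | intermediate
28 | 5-[hydroxy(right-half C9′-yl)methylene] Meldrum's acid | C[C@@H]1CC[C@H]2C(C)(C)[C@@H](O[Si](C)(C)C(C)(C)C)CC[C@]2(C)[C@H]1C(O)=C1C(=O)OC(C)(C)OC1=O | intermediate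
29 | right-half acylketene (C9′–CO–CH=C=O) | C[C@@H]1CC[C@H]2C(C)(C)[C@@H](O[Si](C)(C)C(C)(C)C)CC[C@]2(C)[C@H]1C(=O)C=C=O | intermediate
30 | 7β-yl 3-oxo-3-(right-half C9′-yl)propanoate | C[C@@H]1CC[C@H]2C(C)(C)[C@@H](O[Si](C)(C)C(C)(C)C)CC[C@]2(C)[C@H]1C(=O)CC(=O)O[C@H]1C[C@H]2C(C)(C)[C@@H](O[Si](C)(C)C(C)(C)C)CC[C@]2(C)C=C1C | intermediate
31 | β-keto acid with CO2H on C11 (C11 configuration unassigned, lost on decarboxylation) | CC1=CC[C@H]2C(C)(C)[C@@H](O[Si](C)(C)C(C)(C)C)CC[C@]2(C)[C@H]1C(C(=O)O)C(=O)[C@H]1[C@H](C)CC[C@H]2C(C)(C)[C@@H](O[Si](C)(C)C(C)(C)C)CC[C@]12C | intermediate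
32 | 3β,3′β-bis(TBSO) 12-ketone of the target skeleton | CC1=CC[C@H]2C(C)(C)[C@@H](O[Si](C)(C)C(C)(C)C)CC[C@]2(C)[C@H]1CC(=O)[C@H]1[C@H](C)CC[C@H]2C(C)(C)[C@@H](O[Si](C)(C)C(C)(C)C)CC[C@]12C | intermediate
33 | 3β,3′β-dihydroxy 12-ketone | CC1=CC[C@H]2C(C)(C)[C@@H](O)CC[C@]2(C)[C@H]1CC(=O)[C@H]1[C@H](C)CC[C@H]2C(C)(C)[C@@H](O)CC[C@]12C | intermediate
34 | C12 hydrazone of 33 | CC1=CC[C@H]2C(C)(C)[C@@H](O)CC[C@]2(C)[C@H]1CC(=NN)[C@H]1[C@H](C)CC[C@H]2C(C)(C)[C@@H](O)CC[C@]12C | intermediate
35 | CNP0194061.1 | CC1=CC[C@H]2C(C)(C)[C@@H](O)CC[C@]2(C)[C@H]1CC[C@H]1[C@H](C)CC[C@H]2C(C)(C)[C@@H](O)CC[C@]12C | target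

**Step count**

Total: 19 steps. Longest linear sequence: 15 steps (steps 1–6, 11–15, 16–19).

**Steps most likely to fail**

1. Step 17. The [3,3] shift needs ring B in a boat-like conformer with the C7–O bond pseudoaxial on the β face, and it forms the C9–C11 bond beside the quaternary C10. It may therefore be slower than thermal loss of the acyl unit as acylketene and elimination across ring B. Fallback, setting out from 23 and 17 and rejoining the route at 35:
   - Alcohol 23 is oxidised with Dess–Martin periodinane to aldehyde 24, here isolated.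
   - Horner–Wadsworth–Emmons reaction with benzyl diethylphosphonoacetate (NaH, THF) gives the benzyl (E)-enoate F4.
   - H2 over Pd/C saturates the alkene and cleaves the benzyl ester to give the propanoic acid F5 (C9′–C12H2–C11H2–CO2H).
   - EDC/DMAP esterification with 17 gives the 7β-yl ester F6.
   - Ireland–Claisen rearrangement (LiN(iPr)2, Me3SiCl, THF, −78 → 60 °C) passes through the silyl ketene acetal F7 and forms C9–C11 on the β face to give the trimethylsilyl ester F8; aqueous work-up gives the C11 carboxylic acid F9.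
   - The acid is converted with N-hydroxypyridine-2-thione and EDC into the Barton ester F10, and photolysis with t-BuSH (Barton decarboxylation) gives the bis-silyl ether F11 of the target.
   - HF·pyridine then gives 35.
   
   The silyl ketene acetal rearranges well below 100 °C and no C12 carbonyl has to be removed.

2. Step 5. The tertiary C4 radical may be quenched by a second hydrogen-atom transfer before it adds to the aldehyde, or the aldehyde may be lost to acetal formation or silane reduction, so that ring A does not close. Fallback, setting out from 10 and rejoining at 11: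
   - HBr in AcOH at 0 °C adds to the isopropenyl group in the Markovnikov sense to give the tertiary bromide F1.
   - Slow addition of Bu3SnH with AIBN in benzene at 80 °C generates the same C4 radical by bromine abstraction; it closes ring A 6-exo onto the aldehyde and the alkoxy radical is trapped by the tin hydride.

3. Step 8. Hydrazone formation at the C9 carbonyl, which lies between two fully substituted carbons, may be slow enough for hydrazine to open the epoxide at C7 instead, giving pyrazoline-type products without transposition. Fallback, setting out from 13 and rejoining at 15: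
   - NaBH4 in MeOH reduces the C9 ketone to the epoxy alcohol F2 (either C9 epimer serves).
   - PhOC(S)Cl with pyridine and DMAP gives the phenyl thionocarbonate F3.
   - Bu3SnH/AIBN in toluene at 100 °C generates the C9 radical, which opens the epoxide by C8–O cleavage to the C7 alkoxy radical; hydrogen transfer from the tin hydride gives the 7α-ol 15.

**Further compounds**

F1 | step 5 | (5R,6S)-5-(2-bromopropan-2-yl)-2,6-dimethyl-6-(3-oxopropyl)cyclohex-2-en-1-one | CC1=CC[C@@H](C(C)(C)Br)[C@](C)(CCC=O)C1=O
F2 | step 8 | 7α,8α-epoxy-3β-TBSO-4,4,8,10-tetramethyl-5α-decalin-9-ol (C9 unassigned) | C[C@@]12O[C@@H]1C[C@H]3C(C)(C)[C@@H](O[Si](C)(C)C(C)(C)C)CC[C@]3(C)C2O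
F3 | step 8 | O-phenyl thionocarbonate of F2 | C[C@@]12O[C@@H]1C[C@H]3C(C)(C)[C@@H](O[Si](C)(C)C(C)(C)C)CC[C@]3(C)C2OC(=S)Oc1ccccc1
F4 | step 17 | benzyl (E)-3-(right-half C9′-yl)prop-2-enoate | C[C@@H]1CC[C@H]2C(C)(C)[C@@H](O[Si](C)(C)C(C)(C)C)CC[C@]2(C)[C@H]1/C=C/C(=O)OCc1ccccc1
F5 | step 17 | 3-(right-half C9′-yl)propanoic acid | C[C@@H]1CC[C@H]2C(C)(C)[C@@H](O[Si](C)(C)C(C)(C)C)CC[C@]2(C)[C@H]1CCC(=O)O
F6 | step 17 | 7β-yl ester of F5 with 17 | C[C@@H]1CC[C@H]2C(C)(C)[C@@H](O[Si](C)(C)C(C)(C)C)CC[C@]2(C)[C@H]1CCC(=O)O[C@H]1C[C@H]2C(C)(C)[C@@H](O[Si](C)(C)C(C)(C)C)CC[C@]2(C)C=C1C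
F7 | step 17 | trimethylsilyl ketene acetal of F6 (alkene geometry unassigned) | C[C@@H]1CC[C@H]2C(C)(C)[C@@H](O[Si](C)(C)C(C)(C)C)CC[C@]2(C)[C@H]1CC=C(O[Si](C)(C)C)O[C@H]1C[C@H]2C(C)(C)[C@@H](O[Si](C)(C)C(C)(C)C)CC[C@]2(C)C=C1C
F8 | step 17 | trimethylsilyl ester of the rearranged C11 acid (C11 unassigned) | CC1=CC[C@H]2C(C)(C)[C@@H](O[Si](C)(C)C(C)(C)C)CC[C@]2(C)[C@H]1C(C(=O)O[Si](C)(C)C)C[C@H]1[C@H](C)CC[C@H]2C(C)(C)[C@@H](O[Si](C)(C)C(C)(C)C)CC[C@]12C
F9 | step 17 | bis-silyl target skeleton with CO2H on C11 (C11 unassigned) | CC1=CC[C@H]2C(C)(C)[C@@H](O[Si](C)(C)C(C)(C)C)CC[C@]2(C)[C@H]1C(C(=O)O)C[C@H]1[C@H](C)CC[C@H]2C(C)(C)[C@@H](O[Si](C)(C)C(C)(C)C)CC[C@]12C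
F10 | step 17 | Barton ester (N-acyloxypyridine-2-thione) of F9 | CC1=CC[C@H]2C(C)(C)[C@@H](O[Si](C)(C)C(C)(C)C)CC[C@]2(C)[C@H]1C(C(=O)On1ccccc1=S)C[C@H]1[C@H](C)CC[C@H]2C(C)(C)[C@@H](O[Si](C)(C)C(C)(C)C)CC[C@]12C
F11 | step 17 | 3β,3′β-bis(TBS) ether of the target | CC1=CC[C@H]2C(C)(C)[C@@H](O[Si](C)(C)C(C)(C)C)CC[C@]2(C)[C@H]1CC[C@H]1[C@H](C)CC[C@H]2C(C)(C)[C@@H](O[Si](C)(C)C(C)(C)C)CC[C@]12C
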